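**Plan**
Numbering (briarane): C1 quaternary ring-fusion carbon (methyl C15), C2 senecioyloxy carbon, C5=C6 olefin (methyl C16), C7 lactone CH–O, C8=C17 butenolide olefin (methyl C18, carbonyl C19), C10 ring-fusion CH, C11/C12 epoxide (methyl C20), C13 CH2, C14 acetoxy carbon; β is the face of C15.
Retrosynthesis cuts C5=C6 (ring-closing metathesis), C8=C17 and C8–C9 (Horner–Wadsworth–Emmons annulation after Fukuyama acylation), the epoxide, C13–C14 ([2,3]-Wittig ring expansion of a 2-lithio-5-vinyloxolane), C11–C12 (vinyl addition), C1–C10 (dianionic Ireland–Claisen) and C1–C2 (aldol).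
Forward: aldol, Claisen (acyclic C1/C2/C10 triad), temporary oxolane (O, C14, C1, C10, C11), cyclohexene by the key step, epoxide, butenolide, ten-membered ring last.
Enabling feature: in the six-membered ring the oxygen-bearing C14 lies 1,4 to the methyl-bearing epoxide carbon C11 with C13–C12 between them, so the ring without its epoxide is a cyclohex-3-enol, the [2,3]-Wittig retron of an ether bridging C14 and C11 through C1 and C10; the oxygen that finally carries the acetate starts as the C11 ketone oxygen.
Stereochemistry: C2 from the auxiliary aldol; C1 and C10 from the chelated-enolate Claisen; C14 by chirality transfer from the temporary C11 centre (Felkin–Anh vinyl addition); C11/C12 by vanadium delivery from the C9 hydroxyl; C7 from (S)-α-hydroxy-γ-butyrolactone; the 5Z olefin from ring constraint.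

Key step: step 13

Step 1
Reactants: 1 4-methylpent-4-en-1-ol
Product: 2 4-methylpent-4-enal
Conditions: TEMPO (cat.), PhI(OAc)2, CH2Cl2, 25 °C
Reagents that add atoms: none
Why: Oxoammonium (TEMPO) oxidation of a primary alcohol should stop at the volatile aldehyde and leave the 1,1-disubstituted olefin untouched.

Step 2
Reactants: 2 4-methylpent-4-enal; 3 (R)-4-benzyl-3-propanoyl-1,3-oxazolidin-2-one
Product: 5 (R)-4-benzyl-3-[(2R,3S)-3-hydroxy-2,6-dimethylhept-6-enoyl]-1,3-oxazolidin-2-one, via dibutylboron enolate 4 (not isolated)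
Conditions: n-Bu2BOTf, i-Pr2NEt, CH2Cl2, −78 → 0 °C; then 2, −78 → 0 °C; pH 7 buffer, MeOH, H2O2
Reagents that add atoms: none
Why: Evans syn aldol, in which the (Z)-boron enolate reacts through a closed chair transition state on the face away from the benzyl group of the (R)-auxiliary, so the carbinol that becomes C2 is set as (S) while the adjacent methine is erased later.

Step 3
Reactants: 5 aldol adduct
Product: 7 (2R,3S)-3-hydroxy-2,6-dimethylhept-6-enoic acid, via lithium peroxycarboxylate 6 (not isolated)
Conditions: LiOH, H2O2, THF/H2O, 0 °C; then Na2SO3; HCl to pH 2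
Reagents that add atoms: hydrogen peroxide (OO)
Why: Hydroperoxide attacks the exocyclic imide carbonyl selectively and the peracid salt is reduced by sulfite, which should release the acid without retro-aldol and return the auxiliary.

Step 4
Reactants: 8 (E)-but-2-ene-1,4-diol
Product: 9 (E)-4-[(triisopropylsilyl)oxy]but-2-en-1-ol
Conditions: NaH (1.0 equiv), THF, 0 °C; then i-Pr3SiCl, 0 → 25 °C
Reagents that add atoms: chlorotriisopropylsilane (CC(C)[Si](Cl)(C(C)C)C(C)C)
Why: Monosilylation of a symmetrical diol through its poorly soluble monosodium alkoxide should favour the mono-ether.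

Step 5
Reactants: 7 hydroxy acid; 9 allylic alcohol
Product: 10 (E)-4-[(triisopropylsilyl)oxy]but-2-en-1-yl (2R,3S)-3-hydroxy-2,6-dimethylhept-6-enoate
Conditions: EDC·HCl, DMAP, CH2Cl2, 0 → 25 °C
Reagents that add atoms: none
Why: Steglich-type carbodiimide esterification, in which the unhindered primary allylic alcohol should outcompete the secondary β-hydroxyl of the acid.

Step 6
Reactants: 10 allyl ester
Product: 12 (2S,3S)-2-[(1S)-1-hydroxy-4-methylpent-4-en-1-yl]-2-methyl-3-{[(triisopropylsilyl)oxy]methyl}pent-4-enoic acid, via dilithium enolate alkoxide 11 (not isolated)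
Conditions: LiN(i-Pr)2 (3 equiv), THF, −78 → 25 °C, then 45 °C; aq. HCl
Reagents that add atoms: none
Why: Dianionic Ireland–Claisen rearrangement, in which lithium chelation between the alkoxide and enolate oxygens fixes the enolate geometry (C2 cis to OLi), the allyl unit approaches anti to the C3 chain, and the chair transition state with the (E)-olefin substituent equatorial creates quaternary C1 and C10 with the relative and absolute configuration of the target.

Step 7
Reactants: 12 Claisen acid
Product: 13 methyl ester of 12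
Conditions: TMSCHN2, MeOH/toluene, 0 °C
Reagents that add atoms: (trimethylsilyl)diazomethane (C[Si](C)(C)C=[N+]=[N-])
Why: Diazoalkane methylation of the hindered neopentyl acid proceeds at the carboxylate oxygen and does not touch the free hydroxyl or the olefins.

Step 8
Reactants: 13 hydroxy ester
Product: 14 C2 triethylsilyl ether of 13
Conditions: Et3SiOTf, 2,6-lutidine, CH2Cl2, −78 → 0 °C
Reagents that add atoms: triethylsilyl trifluoromethanesulfonate (CC[Si](CC)(CC)OS(=O)(=O)C(F)(F)F)
Why: The silyl triflate is reactive enough to cap the hindered C2 carbinol next to the quaternary centre, giving a group that can later be removed in the presence of the primary triisopropylsilyl ether.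

Step 9
Reactants: 14 silyl ether
Product: 15 methyl (2S,3S)-2-methyl-4-oxo-2-{(1S)-4-methyl-1-[(triethylsilyl)oxy]pent-4-en-1-yl}-3-{[(triisopropylsilyl)oxy]methyl}pentanoate
Conditions: PdCl2 (10 mol %), CuCl (30 mol %), O2 (1 atm), DMF/H2O 7:1, 25 °C
Reagents that add atoms: water (O)
Why: Tsuji–Wacker oxidation by divalent palladium converts the monosubstituted vinyl group into the methyl ketone (C11=O with C20) with Markovnikov selectivity, while the 1,1-disubstituted olefin is a poor substrate under these conditions.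

Step 10
Reactants: 15 methyl ketone
Product: 17 3,5-dimethyl-3-{(1S)-4-methyl-1-[(triethylsilyl)oxy]pent-4-en-1-yl}-4-{[(triisopropylsilyl)oxy]methyl}-5-vinyloxolan-2-one (5-vinyl cis to 4-CH2OSi and to 3-CH3), via bromomagnesium alkoxide 16 (not isolated)
Conditions: CH2=CHMgBr, THF, −78 → 25 °C; aq. NH4Cl
Reagents that add atoms: vinylmagnesium bromide (C=C[Mg]Br)
Why: Felkin–Anh addition of the vinyl Grignard reagent anti to the quaternary C1 substituent should place the vinyl group cis to the C9 arm once the tertiary alkoxide closes onto the methyl ester (5-exo-trig lactonization), which sets the temporary C11 centre that the key step reads.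

Step 11
Reactants: 17 lactone
Product: 18 oxolan-2-ol (lactol) of 17
Conditions: i-Bu2AlH (1.2 equiv), CH2Cl2, −78 °C; aq. potassium sodium tartrate
Reagents that add atoms: none
Why: Low-temperature hydride reduction of a hindered γ-lactone should stop at the lactol because the tetrahedral aluminate is stable at −78 °C.

Step 12
Reactants: 18 lactol
Product: 19 2-(phenylsulfanyl)oxolane
Conditions: PhSSPh, n-Bu3P, THF, 25 °C
Reagents that add atoms: diphenyl disulfide (c1ccc(SSc2ccccc2)cc1)
Why: Disulfide/phosphine activation of the anomeric hydroxyl (oxyphosphonium, then thiolate capture through the oxocarbenium ion) gives the O,S-acetal under neutral conditions that spare the tertiary allylic ether and both silyl ethers.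

Step 13
Reactants: 19 2-(phenylsulfanyl)oxolane
Product: 21 4,6-dimethyl-6-{(1S)-4-methyl-1-[(triethylsilyl)oxy]pent-4-en-1-yl}-5-{[(triisopropylsilyl)oxy]methyl}cyclohex-3-en-1-ol (14α-OH), via 2-lithiooxolane 20 (not isolated)
Conditions: lithium 4,4'-di-tert-butylbiphenylide (2.5 equiv), THF, −78 °C, then −78 → −30 °C; aq. NH4Cl
Reagents that add atoms: none
Why: Proposed new method: Two-electron reduction of the C14–S bond gives the 2-lithiooxolane 20, whose carbanion attacks the vinyl terminus C13 while the allylic C11–O bond breaks in a [2,3]-sigmatropic (Wittig) shift, so the ring oxygen stays on C14 as the alkoxide and the C11=C12 olefin appears inside the new carbocycle. The closest known reaction types are the Still–Wittig rearrangement of α-lithio allyl ethers made by reductive lithiation of O,S-acetals or by tin–lithium exchange and the Claisen ring enlargement of 2-methylene-5-vinyloxolanes to cycloheptenones, which shows that a sigmatropic shift across a vinyl-substituted oxolane is geometrically possible; the one-atom-shorter carbanion version on an oxolane has not been shown. The six-membered ring (C1, C10, C11, C12, C13, C14) closes in a 6-endo sense with respect to the allyl unit, as a syn SN2′ ring expansion through a five-membered envelope transition state (C14, O, C11, C12, C13) that resembles a 7-oxabicyclo[2.2.1]heptene. C14 is the only new stereocentre and is set by chirality transfer from C11: the vinyl group sits on the oxolane face that carries the C1 methyl group and the C9 arm, C13 can only reach C14 on that face, and the oxygen therefore ends cis to the C2 arm and trans to the C1 methyl group (14α), while the C11 centre is consumed. The step needs the [2,3] shift to outrun the [1,2] shift, protonation and retro-[3+2] cleavage of the lithiated oxolane; the [1,2] path would give a strained cyclobutanol, the temperature is kept at or below −30 °C, and the shift is expected to proceed with inversion from the epimer that has lithium anti to the vinyl group, which the planar radical and the equilibrating organolithium can supply whatever the sulfide configuration. The silyl ethers and the 1,1-disubstituted olefin are inert to the arene radical anion at these temperatures, and C–S cleavage is far faster than reduction of the allylic C–O bond.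

Step 14
Reactants: 21 cyclohexenol
Product: 22 14-O-acetate of 21
Conditions: Ac2O, DMAP, pyridine, 25 → 40 °C
Reagents that add atoms: acetic anhydride (CC(=O)OC(C)=O)
Why: DMAP-catalysed acylation through the N-acetylpyridinium ion should acetylate the hindered axial alcohol, the only free hydroxyl in the molecule.

Step 15
Reactants: 22 acetate
Product: 23 C2 alcohol (triethylsilyl group of 22 removed)
Conditions: PPTS, MeOH/CH2Cl2, 25 °C
Reagents that add atoms: none
Why: Acid-catalysed methanolysis cleaves a triethylsilyl ether much faster than a primary triisopropylsilyl ether and does not touch the acetate.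

Step 16
Reactants: 23 C2 alcohol
Product: 24 2-O-(3-methylbut-2-enoate) of 23
Conditions: 3-methylbut-2-enoyl chloride, DMAP, pyridine, CH2Cl2, 0 → 25 °C
Reagents that add atoms: 3-methylbut-2-enoyl chloride (CC(C)=CC(=O)Cl)
Why: Acylation through the N-acylpyridinium salt without a trialkylamine should avoid vinylketene formation and so keep the senecioate double bond in conjugation.

Step 17
Reactants: 24 senecioate
Product: 25 primary C9 alcohol (triisopropylsilyl group of 24 removed)
Conditions: HF·pyridine, pyridine, THF, 0 → 25 °C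
Reagents that add atoms: none
Why: Buffered fluoride desilylation leaves both esters in place and avoids the alkoxide that could trigger acyl migration.

Step 18
Reactants: 25 homoallylic alcohol
Product: 26 11β,12β-epoxide of 25
Conditions: VO(acac)2 (5 mol %), t-BuOOH (decane), CH2Cl2, 0 → 25 °C
Reagents that add atoms: tert-butyl hydroperoxide (CC(C)(C)OO)
Why: Vanadium-catalysed epoxidation of a homoallylic alcohol delivers oxygen from the alkoxide-bound peroxide to the olefin face that carries the CH2OH arm (β, setting C11 and C12), while the remote 1,1-disubstituted olefin and the electron-poor senecioate olefin have no hydroxyl to direct the metal.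

Step 19
Reactants: 26 epoxy alcohol
Product: 27 C9 iodide of 26
Conditions: I2, PPh3, imidazole, CH2Cl2, 0 °C
Reagents that add atoms: iodine (II)
Why: Appel-type iodination through the alkoxyphosphonium ion is fast for a primary alcohol at 0 °C, conditions routinely used on epoxy alcohols.

Step 20
Reactants: 28 (S)-3-hydroxyoxolan-2-one
Product: 29 (S)-2-hydroxy-4-(phenylselanyl)butanoic acid
Conditions: PhSeSePh, Na, THF; then 28, DMF, 100 °C; aq. HCl
Reagents that add atoms: diphenyl diselenide (c1ccc([Se][Se]c2ccccc2)cc1)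
Why: The soft selenolate opens the lactone by SN2 attack at the O–CH2 carbon, which leaves the carbinol stereocentre (future C7) untouched and installs a latent vinyl group.

Step 21
Reactants: 29 hydroxy acid
Product: 30 S-ethyl (S)-2-hydroxy-4-(phenylselanyl)butanethioate
Conditions: EtSH, DCC, DMAP (cat.), CH2Cl2, 0 °C
Reagents that add atoms: ethanethiol (CCS)
Why: Carbodiimide thioesterification, in which the thiol is a far better nucleophile than the α-hydroxyl toward the O-acylisourea.

Step 22
Reactants: 30 hydroxy thioester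
Product: 31 S-ethyl (2S)-2-{[2-(diethoxyphosphoryl)propanoyl]oxy}-4-(phenylselanyl)butanethioate
Conditions: 2-(diethoxyphosphoryl)propanoic acid, DCC, DMAP, CH2Cl2, 0 → 25 °C
Reagents that add atoms: 2-(diethoxyphosphoryl)propanoic acid (CC(C(=O)O)P(=O)(OCC)OCC)
Why: Steglich esterification of the secondary alcohol installs the phosphonate that will later supply C17, C18 and C19 of the butenolide.

Step 23
Reactants: 27 epoxy iodide; 31 phosphonate thioester
Product: 33 C8 ketone (C9–C8 bond formed; C7 bears the phosphonopropanoate and the 2-(phenylselanyl)ethyl group), via alkylzinc iodide 32 (not isolated)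
Conditions: Zn dust, LiCl, THF, 25 °C; then 31, PdCl2(PPh3)2 (10 mol %), toluene, 25 °C
Reagents that add atoms: none
Why: Fukuyama coupling, in which direct zinc insertion gives an alkylzinc iodide mild enough for the esters and the epoxide, and zerovalent palladium transfers the alkyl group to the thioester to give the ketone without over-addition and under neutral conditions that should preserve the α-acyloxy stereocentre.

Step 24
Reactants: 33 α-acyloxy ketone
Product: 34 butenolide carrying a 2-(phenylselanyl)ethyl group on C7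
Conditions: LiCl, i-Pr2NEt, MeCN, 25 °C
Reagents that add atoms: none
Why: Intramolecular Horner–Wadsworth–Emmons olefination under LiCl/amine conditions closes the five-membered lactone by 5-exo attack of the phosphonate carbanion on the C8 ketone and elimination, giving the C8=C17 olefin.

Step 25
Reactants: 34 selenide
Product: 36 7-vinyl butenolide (metathesis precursor), via selenoxide 35 (not isolated)
Conditions: H2O2 (30 %), pyridine, CH2Cl2, 0 → 25 °C
Reagents that add atoms: none
Why: Oxidation to the selenoxide and syn elimination at room temperature can only involve the C6 hydrogens and so gives the terminal vinyl group under conditions that spare the epoxide and the other olefins.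

Step 26
Reactants: 36 seco-diene
Product: 37 malayenolide D
Conditions: second-generation Hoveyda–Grubbs catalyst (10 mol %), toluene (1 mM), 80 °C
Reagents that add atoms: none
Why: Ring-closing metathesis between the monosubstituted C6 vinyl group and the 1,1-disubstituted C5 olefin releases ethene and should give the (Z)-trisubstituted C5=C6 olefin favoured in the ten-membered ring held by the trans-fused cyclohexane and the butenolide, the tetrasubstituted and ester-conjugated olefins being inert.

**Compound list**
1 | 4-methylpent-4-en-1-ol | CC(=C)CCCO | starting material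
2 | 4-methylpent-4-enal | CC(=C)CCC=O | intermediate
3 | (R)-4-benzyl-3-propanoyl-1,3-oxazolidin-2-one | CCC(=O)N1[C@H](Cc2ccccc2)COC1=O | starting material
4 | dibutylboron (Z)-enolate of 3 | C/C=C(\OB(CCCC)CCCC)N1[C@H](Cc2ccccc2)COC1=O | intermediate
5 | (R)-4-benzyl-3-[(2R,3S)-3-hydroxy-2,6-dimethylhept-6-enoyl]-1,3-oxazolidin-2-one | C=C(C)CC[C@H](O)[C@@H](C)C(=O)N1[C@H](Cc2ccccc2)COC1=O | intermediate
6 | lithium (2R,3S)-3-hydroxy-2,6-dimethylhept-6-eneperoxoate | [Li+].[O-]OC(=O)[C@H](C)[C@@H](O)CCC(C)=C | intermediate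
7 | (2R,3S)-3-hydroxy-2,6-dimethylhept-6-enoic acid | OC(=O)[C@H](C)[C@@H](O)CCC(C)=C | intermediate
8 | (E)-but-2-ene-1,4-diol | OC/C=C/CO | starting material
9 | (E)-4-[(triisopropylsilyl)oxy]but-2-en-1-ol | OC/C=C/CO[Si](C(C)C)(C(C)C)C(C)C | intermediate
10 | (E)-4-[(triisopropylsilyl)oxy]but-2-en-1-yl (2R,3S)-3-hydroxy-2,6-dimethylhept-6-enoate | C=C(C)CC[C@H](O)[C@@H](C)C(=O)OC/C=C/CO[Si](C(C)C)(C(C)C)C(C)C | intermediate
11 | chelated dilithium alkoxide/(Z)-enolate of 10 (OLi cis to the carbinol carbon) | C/C(=C(/O[Li])OC/C=C/CO[Si](C(C)C)(C(C)C)C(C)C)[C@@H](O[Li])CCC(C)=C | intermediate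
12 | (2S,3S)-2-[(1S)-1-hydroxy-4-methylpent-4-en-1-yl]-2-methyl-3-{[(triisopropylsilyl)oxy]methyl}pent-4-enoic acid | C=C(C)CC[C@H](O)[C@@](C)(C(=O)O)[C@H](C=C)CO[Si](C(C)C)(C(C)C)C(C)C | intermediate
13 | methyl (2S,3S)-2-[(1S)-1-hydroxy-4-methylpent-4-en-1-yl]-2-methyl-3-{[(triisopropylsilyl)oxy]methyl}pent-4-enoate | C=C(C)CC[C@H](O)[C@@](C)(C(=O)OC)[C@H](C=C)CO[Si](C(C)C)(C(C)C)C(C)C | intermediate
14 | methyl (2S,3S)-2-methyl-2-{(1S)-4-methyl-1-[(triethylsilyl)oxy]pent-4-en-1-yl}-3-{[(triisopropylsilyl)oxy]methyl}pent-4-enoate | C=C(C)CC[C@H](O[Si](CC)(CC)CC)[C@@](C)(C(=O)OC)[C@H](C=C)CO[Si](C(C)C)(C(C)C)C(C)C | intermediate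
15 | methyl (2S,3S)-2-methyl-4-oxo-2-{(1S)-4-methyl-1-[(triethylsilyl)oxy]pent-4-en-1-yl}-3-{[(triisopropylsilyl)oxy]methyl}pentanoate | C=C(C)CC[C@H](O[Si](CC)(CC)CC)[C@@](C)(C(=O)OC)[C@H](C(C)=O)CO[Si](C(C)C)(C(C)C)C(C)C | intermediate
16 | bromomagnesium tertiary alkoxide from vinyl addition to 15 (C11 bears methyl, vinyl and OMgBr) | C=C(C)CC[C@H](O[Si](CC)(CC)CC)[C@@](C)(C(=O)OC)[C@H]([C@@](C)(C=C)O[Mg]Br)CO[Si](C(C)C)(C(C)C)C(C)C | intermediate
17 | 3,5-dimethyl-3-{(1S)-4-methyl-1-[(triethylsilyl)oxy]pent-4-en-1-yl}-4-{[(triisopropylsilyl)oxy]methyl}-5-vinyloxolan-2-one (5-vinyl cis to 4-CH2OSi and to 3-CH3; C1, C2, C10 as in 37) | C=C(C)CC[C@H](O[Si](CC)(CC)CC)[C@@]1(C)C(=O)O[C@](C)(C=C)[C@@H]1CO[Si](C(C)C)(C(C)C)C(C)C | intermediate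
18 | oxolan-2-ol (lactol) of 17, both anomers | C=C(C)CC[C@H](O[Si](CC)(CC)CC)[C@@]1(C)C(O)O[C@](C)(C=C)[C@@H]1CO[Si](C(C)C)(C(C)C)C(C)C | intermediate
19 | 2-(phenylsulfanyl)oxolane from 18, both anomers | C=C(C)CC[C@H](O[Si](CC)(CC)CC)[C@@]1(C)C(Sc2ccccc2)O[C@](C)(C=C)[C@@H]1CO[Si](C(C)C)(C(C)C)C(C)C | intermediate
20 | 2-lithiooxolane from 19 | C=C(C)CC[C@H](O[Si](CC)(CC)CC)[C@@]1(C)C([Li])O[C@](C)(C=C)[C@@H]1CO[Si](C(C)C)(C(C)C)C(C)C | intermediate
21 | 4,6-dimethyl-6-{(1S)-4-methyl-1-[(triethylsilyl)oxy]pent-4-en-1-yl}-5-{[(triisopropylsilyl)oxy]methyl}cyclohex-3-en-1-ol (14α-OH trans to the C1 methyl; C1 methyl cis to CH2OSi) | C=C(C)CC[C@H](O[Si](CC)(CC)CC)[C@@]1(C)[C@@H](O)CC=C(C)[C@@H]1CO[Si](C(C)C)(C(C)C)C(C)C | intermediate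
22 | 14-O-acetate of 21 | C=C(C)CC[C@H](O[Si](CC)(CC)CC)[C@@]1(C)[C@@H](OC(C)=O)CC=C(C)[C@@H]1CO[Si](C(C)C)(C(C)C)C(C)C | intermediate
23 | 14-acetoxy C2 alcohol (triethylsilyl group removed) | C=C(C)CC[C@H](O)[C@@]1(C)[C@@H](OC(C)=O)CC=C(C)[C@@H]1CO[Si](C(C)C)(C(C)C)C(C)C | intermediate
24 | 14-acetoxy 2-(3-methylbut-2-enoyloxy) C9 triisopropylsilyl ether | C=C(C)CC[C@H](OC(=O)C=C(C)C)[C@@]1(C)[C@@H](OC(C)=O)CC=C(C)[C@@H]1CO[Si](C(C)C)(C(C)C)C(C)C | intermediate
25 | primary C9 alcohol from 24 | C=C(C)CC[C@H](OC(=O)C=C(C)C)[C@@]1(C)[C@@H](OC(C)=O)CC=C(C)[C@@H]1CO | intermediate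
26 | 11β,12β-epoxide of 25 (epoxide cis to the CH2OH arm and the C1 methyl, trans to the acetate) | C=C(C)CC[C@H](OC(=O)C=C(C)C)[C@@]1(C)[C@@H](OC(C)=O)C[C@@H]2O[C@]2(C)[C@@H]1CO | intermediate
27 | C9 iodide of 26 | C=C(C)CC[C@H](OC(=O)C=C(C)C)[C@@]1(C)[C@@H](OC(C)=O)C[C@@H]2O[C@]2(C)[C@@H]1CI | intermediate
28 | (S)-3-hydroxyoxolan-2-one ((S)-α-hydroxy-γ-butyrolactone) | O=C1OCC[C@@H]1O | starting material
29 | (S)-2-hydroxy-4-(phenylselanyl)butanoic acid | O=C(O)[C@@H](O)CC[Se]c1ccccc1 | intermediate
30 | S-ethyl (S)-2-hydroxy-4-(phenylselanyl)butanethioate | CCSC(=O)[C@@H](O)CC[Se]c1ccccc1 | intermediate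
31 | S-ethyl (2S)-2-{[2-(diethoxyphosphoryl)propanoyl]oxy}-4-(phenylselanyl)butanethioate (phosphonate carbon as a mixture) | CCSC(=O)[C@@H](OC(=O)C(C)P(=O)(OCC)OCC)CC[Se]c1ccccc1 | intermediate
32 | C9 alkylzinc iodide from 27 | C=C(C)CC[C@H](OC(=O)C=C(C)C)[C@@]1(C)[C@@H](OC(C)=O)C[C@@H]2O[C@]2(C)[C@@H]1C[Zn]I | intermediate
33 | C8 ketone: C9H2–C(=O)–C7H(O-phosphonopropanoyl)–CH2CH2SePh on the epoxycyclohexane core, (7S) | C=C(C)CC[C@H](OC(=O)C=C(C)C)[C@@]1(C)[C@@H](OC(C)=O)C[C@@H]2O[C@]2(C)[C@@H]1CC(=O)[C@@H](OC(=O)C(C)P(=O)(OCC)OCC)CC[Se]c1ccccc1 | intermediate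
34 | (7S)-butenolide (3-methyl-5H-furan-2-one linked through C4 to C9) carrying 5-[2-(phenylselanyl)ethyl] | C=C(C)CC[C@H](OC(=O)C=C(C)C)[C@@]1(C)[C@@H](OC(C)=O)C[C@@H]2O[C@]2(C)[C@@H]1CC3=C(C)C(=O)O[C@H]3CC[Se]c4ccccc4 | intermediate
35 | selenoxide of 34 | C=C(C)CC[C@H](OC(=O)C=C(C)C)[C@@]1(C)[C@@H](OC(C)=O)C[C@@H]2O[C@]2(C)[C@@H]1CC3=C(C)C(=O)O[C@H]3CC[Se](=O)c4ccccc4 | intermediate
36 | (7S)-7-vinyl butenolide, seco-diene for ring closure | C=C(C)CC[C@H](OC(=O)C=C(C)C)[C@@]1(C)[C@@H](OC(C)=O)C[C@@H]2O[C@]2(C)[C@@H]1CC3=C(C)C(=O)O[C@H]3C=C | intermediate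
37 | malayenolide D | CC(=O)O[C@H]1C[C@@H]2O[C@]2(C)[C@@H]2CC3=C(C)C(=O)O[C@H]3/C=C(/C)CC[C@H](OC(=O)C=C(C)C)[C@@]12C | target

Total step count: 26. Longest linear sequence: 22 steps (steps 1–3, 5–19 and 23–26, from 1 to 37).

**Steps most likely to fail**

1. Step 13 (proposed new method). The lithiated oxolane may be protonated, may fragment (retro-[3+2] cleavage or opening at the allylic C–O bond), or may carry lithium on the face from which the shift is slow, so that ring expansion is outrun. Fallback by known chemistry, setting out from 15 and returning at 21: Wittig methylenation of the ketone (Ph3P=CH2, THF) should give the isopropenyl ester F1; reduction with i-Bu2AlH gives the neopentyl alcohol F2 and Dess–Martin oxidation the aldehyde F3; reagent-controlled allylboration with the appropriate antipode of B-allyldiisopinocampheylborane sets C14 and gives the homoallylic alcohol F4; ring-closing metathesis of the allyl and isopropenyl groups (second-generation Grubbs catalyst, CH2Cl2, 40 °C) closes the cyclohexene and gives 21.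

2. Step 26. Initiation at the hindered, allylically oxygenated vinyl group may be slow and intermolecular metathesis may compete with closure of a ten-membered ring that already holds the rigid butenolide; olefin geometry could also drift. Fallback, setting out from 33 and returning at 37, closes the ring before the butenolide exists: selenoxide elimination on 33 (H2O2, pyridine) gives the vinyl keto phosphonate F5; ring-closing metathesis on this more flexible seco-ketone gives the ten-membered keto phosphonate F6; intramolecular Horner–Wadsworth–Emmons olefination (LiCl, i-Pr2NEt) then annulates the butenolide on the ring and gives 37.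

3. Step 23. Zinc insertion at the β-branched iodide may be slow, zinc salts may open the epoxide, and the acidic phosphonate may protonate the organozinc. Fallback, setting out from 29 and 27 and returning at 34, brings in a preformed butenolide and avoids both the organozinc and the phosphonate: esterification of 29 (TMSCHN2) gives the methyl ester F7; propanoylation (propanoyl chloride, pyridine) gives the diester F8; Dieckmann cyclization (LiN(SiMe3)2, THF, −78 °C) gives the tetronic acid F9; oxalyl bromide/DMF gives the 4-bromobutenolide F10; nickel-catalysed reductive cross-electrophile coupling of 27 with F10 (NiCl2·glyme, 4,4'-di-tert-butyl-2,2'-bipyridine, Mn powder, DMA) forms the C8–C9 bond and gives 34.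

Further compounds
F1 | step 13 | methyl (2S,3S)-2-methyl-2-{(1S)-4-methyl-1-[(triethylsilyl)oxy]pent-4-en-1-yl}-4-methyl-3-{[(triisopropylsilyl)oxy]methyl}pent-4-enoate (isopropenyl ester) | C=C(C)CC[C@H](O[Si](CC)(CC)CC)[C@@](C)(C(=O)OC)[C@H](C(C)=C)CO[Si](C(C)C)(C(C)C)C(C)C
F2 | step 13 | primary alcohol from reduction of F1 | C=C(C)CC[C@H](O[Si](CC)(CC)CC)[C@@](C)(CO)[C@H](C(C)=C)CO[Si](C(C)C)(C(C)C)C(C)C
F3 | step 13 | aldehyde from oxidation of F2 | C=C(C)CC[C@H](O[Si](CC)(CC)CC)[C@@](C)(C=O)[C@H](C(C)=C)CO[Si](C(C)C)(C(C)C)C(C)C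
F4 | step 13 | homoallylic alcohol from allylboration of F3 (C14 carbinol as in 21) | C=C(C)CC[C@H](O[Si](CC)(CC)CC)[C@@](C)([C@@H](O)CC=C)[C@H](C(C)=C)CO[Si](C(C)C)(C(C)C)C(C)C
F5 | step 26 | (7S)-7-vinyl keto phosphonate from selenoxide elimination of 33 | C=C(C)CC[C@H](OC(=O)C=C(C)C)[C@@]1(C)[C@@H](OC(C)=O)C[C@@H]2O[C@]2(C)[C@@H]1CC(=O)[C@@H](OC(=O)C(C)P(=O)(OCC)OCC)C=C
F6 | step 26 | ten-membered (5Z)-8-oxo 7-O-[2-(diethoxyphosphoryl)propanoate] | CC(=O)O[C@H]1C[C@@H]2O[C@]2(C)[C@@H]2CC(=O)[C@@H](OC(=O)C(C)P(=O)(OCC)OCC)/C=C(/C)CC[C@H](OC(=O)C=C(C)C)[C@@]12C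
F7 | step 23 | methyl (S)-2-hydroxy-4-(phenylselanyl)butanoate | COC(=O)[C@@H](O)CC[Se]c1ccccc1
F8 | step 23 | methyl (S)-2-(propanoyloxy)-4-(phenylselanyl)butanoate | COC(=O)[C@@H](OC(=O)CC)CC[Se]c1ccccc1
F9 | step 23 | (S)-4-hydroxy-3-methyl-5-[2-(phenylselanyl)ethyl]furan-2(5H)-one | O=C1O[C@@H](CC[Se]c2ccccc2)C(O)=C1C
F10 | step 23 | (S)-4-bromo-3-methyl-5-[2-(phenylselanyl)ethyl]furan-2(5H)-one | O=C1O[C@@H](CC[Se]c2ccccc2)C(Br)=C1C
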